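## Retrosynthetic overview

1. The lactone ring is the only ring made and it is closed last. The target comes from an open (S)-3-aryl-3-phenylpropanamide whose single free phenol is the one next to the acyl group, which fixes the 8-acyl lactone regiochemistry; debenzylation follows.
2. Key disconnection C4–C4a: a stereospecific Pd cross-coupling of a configurationally defined boron homoenolate of cinnamamide (β-carbon nucleophilic) with a ring A aryl iodide. This reverses the usual phloroglucinol-nucleophile / cinnamate-electrophile pairing and proceeds with inversion.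
3. The boron homoenolate comes from (E)-N,N-dimethylcinnamamide by Cu-catalysed asymmetric β-borylation, which sets the stereocentre.
4. The aryl iodide comes from phloroglucinol: C-acylation with 3-(4-methoxyphenyl)propanoic acid, selective bis-benzylation, ortho-iodination.

Assumption: with cinnamoyl acceptors the ligand (R)-1-[(S)-2-(diphenylphosphino)ferrocenyl]ethyldicyclohexylphosphine is taken to give the (S)-β-boryl product, so its antipode is used in step 4; the sense is checked on the first run by oxidation to the known β-hydroxy amide, and the ligand antipode is swapped if needed.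

## Route

Step 1
Reactants: 1 phloroglucinol; 2 3-(4-methoxyphenyl)propanoic acid
Product: 3 dihydrochalcone 1-(2,4,6-trihydroxyphenyl)-3-(4-methoxyphenyl)propan-1-one
Conditions: BF3·OEt2 (neat), 85 °C, 2 h; aq NaOAc work-up
Reagents that add atoms: none
Why: Friedel–Crafts C-acylation, in which BF3 activates the acid as an acylium equivalent, the threefold-symmetric, very electron-rich phloroglucinol is acylated once, and the chelated boron–ketone complex deactivates the ring toward a second acylation.

Step 2
Reactants: 3 dihydrochalcone
Product: 4 bis-benzyl ether 1-[2,4-bis(benzyloxy)-6-hydroxyphenyl]-3-(4-methoxyphenyl)propan-1-one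
Conditions: BnBr (2.05 equiv), K2CO3 (2.2 equiv), acetone, reflux
Reagents that add atoms: benzyl bromide, BrCc1ccccc1
Why: Williamson etherification alkylates the para hydroxyl and one ortho hydroxyl, while the remaining ortho hydroxyl, hydrogen-bonded to the ketone, is much less nucleophilic and stays free, as in the standard bis-benzylation of phloroacetophenone.

Step 3
Reactants: 4 bis-benzyl ether
Product: 5 aryl iodide 1-[4,6-bis(benzyloxy)-2-hydroxy-3-iodophenyl]-3-(4-methoxyphenyl)propan-1-one
Conditions: NIS (1.05 equiv), TFA (10 mol %), MeCN, 0 °C to rt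
Reagents that add atoms: N-iodosuccinimide, O=C1CCC(=O)N1I
Why: Electrophilic aromatic iodination, in which the free chelated phenol directs iodine to its own ortho carbon in preference to the carbon between the two benzyl ethers, and ring A is far more activated than the anisole ring or the ketone α-position.

Step 4
Reactants: 6 (E)-N,N-dimethylcinnamamide
Product: 8 potassium (R)-[3-(dimethylamino)-3-oxo-1-phenylpropyl]trifluoroborate, via pinacol boronate 7 (not isolated)
Conditions: CuCl (2 mol %), NaOtBu (3 mol %), (S)-1-[(R)-2-(diphenylphosphino)ferrocenyl]ethyldicyclohexylphosphine (4 mol %), B2pin2 (1.1 equiv), MeOH (2 equiv), THF, rt; then aq KHF2 (4 equiv), MeOH, rt; recrystallise from acetone/Et2O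
Reagents that add atoms: bis(pinacolato)diboron, CC1(C)OB(OC1(C)C)B1OC(C)(C)C(C)(C)O1; potassium hydrogen difluoride, [K+].[F-].F
Why: Copper-catalysed asymmetric conjugate borylation, in which the ligated Cu–Bpin species adds boron to the β-carbon on the enantioface chosen by the chiral diphosphine and MeOH protonates the copper enolate, setting the (R) stereocentre and turning the normally electrophilic β-carbon into a nucleophilic boron homoenolate; KHF2 then gives the crystalline trifluoroborate, whose recrystallisation can raise the ee.

Step 5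
Reactants: 5 aryl iodide; 8 potassium (R)-trifluoroborate (1.5 equiv)
Product: 9 (S)-3-{4,6-bis(benzyloxy)-2-hydroxy-3-[3-(4-methoxyphenyl)propanoyl]phenyl}-N,N-dimethyl-3-phenylpropanamide
Conditions: Pd(OAc)2 (10 mol %), XPhos (20 mol %), K2CO3 (3 equiv), CPME/H2O (7:1), 95 °C
Reagents that add atoms: none
Why: Stereospecific Suzuki–Miyaura cross-coupling of a secondary β-trifluoroborato amide with an aryl halide, in which the amide oxygen coordinates boron so that transmetalation to the aryl–palladium–XPhos species is an open, invertive SE2 process and its coordination to palladium then suppresses β-hydride elimination, so (R)-8 gives (S)-9 with the C4 configuration of the target.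

Step 6
Reactants: 9 (S)-hydroxy amide
Product: 11 (S)-5,7-dihydroxy-8-[3-(4-methoxyphenyl)propanoyl]-4-phenylchroman-2-one (CNP0240692.1), via bis-benzyl lactone 10 (not isolated)
Conditions: CSA (1.2 equiv, anhydrous), toluene, 80 °C; then EtOAc, 10% Pd/C, H2 (1 atm), rt; chromatography without alcohols
Reagents that add atoms: none
Why: Acid-promoted lactonisation of the ortho-hydroxy dihydrocinnamamide (accelerated by the flanking benzyloxy and β-phenyl groups in the manner of a trimethyl lock) can use only the single free phenol and so fixes the 8-acyl regiochemistry, after which catalytic hydrogenolysis in a nucleophile-free medium removes both benzyl ethers without opening the lactone, reducing the chelated electron-rich ketone or touching the stereocentre.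

## Compound list

1 | phloroglucinol (benzene-1,3,5-triol) | Oc1cc(O)cc(O)c1 | starting material
2 | 3-(4-methoxyphenyl)propanoic acid | COc1ccc(CCC(=O)O)cc1 | starting material
3 | 1-(2,4,6-trihydroxyphenyl)-3-(4-methoxyphenyl)propan-1-one | COc1ccc(CCC(=O)c2c(O)cc(O)cc2O)cc1 | intermediate
4 | 1-[2,4-bis(benzyloxy)-6-hydroxyphenyl]-3-(4-methoxyphenyl)propan-1-one | COc1ccc(CCC(=O)c2c(O)cc(OCc3ccccc3)cc2OCc2ccccc2)cc1 | intermediate
5 | 1-[4,6-bis(benzyloxy)-2-hydroxy-3-iodophenyl]-3-(4-methoxyphenyl)propan-1-one | COc1ccc(CCC(=O)c2c(O)c(I)c(OCc3ccccc3)cc2OCc2ccccc2)cc1 | intermediate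
6 | (E)-N,N-dimethylcinnamamide [(E)-N,N-dimethyl-3-phenylprop-2-enamide] | CN(C)C(=O)/C=C/c1ccccc1 | starting material
7 | (R)-N,N-dimethyl-3-phenyl-3-(4,4,5,5-tetramethyl-1,3,2-dioxaborolan-2-yl)propanamide | CN(C)C(=O)C[C@@H](B1OC(C)(C)C(C)(C)O1)c1ccccc1 | intermediate
8 | potassium (R)-[3-(dimethylamino)-3-oxo-1-phenylpropyl]trifluoroborate | CN(C)C(=O)C[C@@H]([B-](F)(F)F)c1ccccc1.[K+] | intermediate
9 | (S)-3-{4,6-bis(benzyloxy)-2-hydroxy-3-[3-(4-methoxyphenyl)propanoyl]phenyl}-N,N-dimethyl-3-phenylpropanamide | CN(C)C(=O)C[C@@H](c1ccccc1)c1c(O)c(C(=O)CCc2ccc(OC)cc2)c(OCc2ccccc2)cc1OCc1ccccc1 | intermediate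
10 | (S)-5,7-bis(benzyloxy)-8-[3-(4-methoxyphenyl)propanoyl]-4-phenylchroman-2-one | COc1ccc(CCC(=O)c2c(OCc3ccccc3)cc(OCc3ccccc3)c3c2OC(=O)C[C@H]3c2ccccc2)cc1 | intermediate
11 | (S)-5,7-dihydroxy-8-[3-(4-methoxyphenyl)propanoyl]-4-phenylchroman-2-one (CNP0240692.1) | COc1ccc(CCC(=O)c2c(O)cc(O)c3c2OC(=O)C[C@H]3c2ccccc2)cc1 | target

## Step count and risks

Total steps: 6. Longest linear sequence: 5 (steps 1, 2, 3, 5, 6 from phloroglucinol); step 4 is a one-step convergent branch.

Steps most likely to fail:

Step 5. The aryl iodide carries two ortho oxygen substituents, so transmetalation of the secondary alkyl group may be slow, with protodeboronation or loss of stereospecificity competing. The fallback sets out from 5 and comes back at 9. It exchanges the partners so that the hindered carbon carries boron and the electrophile is small. A Mizoroki–Heck reaction of 5 with N,N-dimethylacrylamide (Pd(OAc)2, P(o-tol)3, K2CO3, DMF, 100 °C) gives (E)-3-{4,6-bis(benzyloxy)-2-hydroxy-3-[3-(4-methoxyphenyl)propanoyl]phenyl}-N,N-dimethylprop-2-enamide F1. Borylation as in step 4, but with the antipodal ligand (R)-1-[(S)-2-(diphenylphosphino)ferrocenyl]ethyldicyclohexylphosphine, gives the (S)-pinacol boronate F2, which KHF2 converts into the potassium (S)-trifluoroborate F3. F3 and bromobenzene under the step 5 conditions, again with inversion, give 9.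

Step 3. Iodination of 4 could go partly to the carbon between the two benzyl ethers or onto the anisole ring. The fallback sets out from 3 and comes back at 5. It places the halogen before the ethers. NIS (1.0 equiv, MeCN, −20 °C) on 3 gives, by the symmetry of ring A, a single mono-iodide, 1-(2,4,6-trihydroxy-3-iodophenyl)-3-(4-methoxyphenyl)propan-1-one F4. BnBr (2 equiv) with K2CO3 then etherifies the para hydroxyl and the less hindered ortho hydroxyl and leaves free the chelated hydroxyl between carbonyl and iodine, which is 5.

Step 6. The acid stage may cause benzyl migration, and the hydrogenolysis stage may reduce the ketone or, if any nucleophile is present, reopen the lactone and scramble it to the 6-acyl isomer. The fallback sets out from 10 and comes back at 11. The sequence is stopped after the acid stage, 10 is isolated, and the benzyl ethers are cleaved without hydrogen by BCl3 (4 equiv) and pentamethylbenzene (6 equiv) in CH2Cl2 at −78 °C, which leaves the remote aryl methyl ether, the ketone and the lactone intact. No new compound is made (F0).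

## Further compounds

F1 | step 5 | (E)-3-{4,6-bis(benzyloxy)-2-hydroxy-3-[3-(4-methoxyphenyl)propanoyl]phenyl}-N,N-dimethylprop-2-enamide | CN(C)C(=O)/C=C/c1c(O)c(C(=O)CCc2ccc(OC)cc2)c(OCc2ccccc2)cc1OCc1ccccc1
F2 | step 5 | (S)-3-{4,6-bis(benzyloxy)-2-hydroxy-3-[3-(4-methoxyphenyl)propanoyl]phenyl}-N,N-dimethyl-3-(4,4,5,5-tetramethyl-1,3,2-dioxaborolan-2-yl)propanamide | CN(C)C(=O)C[C@H](B1OC(C)(C)C(C)(C)O1)c1c(O)c(C(=O)CCc2ccc(OC)cc2)c(OCc2ccccc2)cc1OCc1ccccc1
F3 | step 5 | potassium (S)-{1-{4,6-bis(benzyloxy)-2-hydroxy-3-[3-(4-methoxyphenyl)propanoyl]phenyl}-3-(dimethylamino)-3-oxopropyl}trifluoroborate | CN(C)C(=O)C[C@H]([B-](F)(F)F)c1c(O)c(C(=O)CCc2ccc(OC)cc2)c(OCc2ccccc2)cc1OCc1ccccc1.[K+]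
F4 | step 3 | 1-(2,4,6-trihydroxy-3-iodophenyl)-3-(4-methoxyphenyl)propan-1-one | COc1ccc(CCC(=O)c2c(O)cc(O)c(I)c2O)cc1
F0 | step 6 | none | none
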